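**Retrosynthetic overview**
- Feature: in unit B (the 5,7-dihydroxycoumarin) the benzene ring B (C4a, C5, C6, C7, C8, C8a) carries oxygen on C5, C7 and C8a. This is the 1,3,5 pattern of a poly-beta-carbonyl chain, and the diaryl ether oxygen sits on C8, between C7 and C8a.
- Key disconnection C7–C8: ring B opens to a 2-pyranone, which is the finished lactone ring of unit B. It bears a methyl 3-oxopropanoate chain (C5, C6, C7) on C4a and a CH2OAr group (C8) on C8a, and an intramolecular Claisen condensation closes the ring.
- The keto ester comes from the pyranone carboxylic acid and methyl malonate. The O–C8 bond is made as an alkyl aryl ether by SN2 of 8-hydroxy-7-methoxycoumarin on a bromomethylpyranone, so no aryl–oxygen coupling between two hindered rings is needed.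
- The pyranone comes from tert-butyl acetoacetate and methyl propiolate. The coumarin of unit A comes from 2,3-dihydroxy-4-methoxybenzaldehyde by Wittig olefination and lactonisation.
- Order of ring formation: lactone ring of unit A, then the pyranone (lactone ring of unit B), then benzene ring B.

Key step: step 7

Remark: the target has no stereocentre and its SMILES carries no stereodescriptor. Rotation about the diaryl ether bonds is taken as free, so no stereocontrol is needed.
Remark: C2 to C8a are the coumarin locants of unit B and are used for the same atoms in all precursors. Pyranone positions 5 and 6 are C4a and C8a.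

**Step 1**
Reactants: 1 2,3-dihydroxy-4-methoxybenzaldehyde; 2 ethyl (triphenylphosphoranylidene)acetate
Product: 4 8-hydroxy-7-methoxycoumarin, via ethyl (E)-2,3-dihydroxy-4-methoxycinnamate 3 (not isolated)
Conditions: PhNEt2, reflux (ca. 215 °C), N2
Reagents that add atoms: none
Why: Wittig olefination with the stabilised ylide should give cinnamate 3, which at this temperature isomerises from E to Z and lactonises onto the 2-OH, the only hydroxyl within reach of the ester, so that the 3-OH is left as the free 8-OH of 4 (one-pot Wittig–lactonisation of salicylaldehydes).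

**Step 2**
Reactants: 5 tert-butyl acetoacetate; 6 methyl propiolate
Product: 8 tert-butyl 6-methyl-2-oxo-2H-pyran-5-carboxylate, via Michael adduct 7 (not isolated)
Conditions: DABCO (10 mol %), toluene, 0 → 23 °C; then DBU (20 mol %), 4 Å MS, 110 °C
Reagents that add atoms: none
Why: Amine-catalysed Michael addition of the 1,3-dicarbonyl carbon of 5 to the propiolate gives 7, whose delocalised glutaconate-type anion lets the C=C geometry equilibrate so that the acetyl enol oxygen can lactonise onto the methyl ester with the tert-butyl ester as a spectator (classical 2-pyranone synthesis from a beta-keto ester and a propiolate).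

**Step 3**
Reactants: 8 tert-butyl 6-methyl-2-oxo-2H-pyran-5-carboxylate
Product: 9 tert-butyl 6-(bromomethyl)-2-oxo-2H-pyran-5-carboxylate
Conditions: NBS (1.05 equiv), AIBN (5 mol %), PhCF3, 85 °C
Reagents that add atoms: N-bromosuccinimide, O=C1CCC(=O)N1Br
Why: Wohl–Ziegler bromination, in which hydrogen abstraction from the methyl group at pyranone position 6 gives a radical delocalised over the ring diene, as known for 6-methyl-2-pyranones, while the electron-poor ring resists ionic bromination and NBS keeps HBr too low to harm the tert-butyl ester.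

**Step 4**
Reactants: 4 8-hydroxy-7-methoxycoumarin; 9 tert-butyl 6-(bromomethyl)-2-oxo-2H-pyran-5-carboxylate
Product: 10 tert-butyl 6-{[(7-methoxy-2-oxo-2H-chromen-8-yl)oxy]methyl}-2-oxo-2H-pyran-5-carboxylate
Conditions: K2CO3 (1.5 equiv), acetone, 23 → 40 °C
Reagents that add atoms: none
Why: Williamson ether synthesis, in which the phenoxide of 4 displaces bromide by SN2 at a primary, allylic-type, carbonyl-activated carbon, setting the O–C8 bond of the later diaryl ether while C8 is still sp3 and unhindered, under a base too weak to open either lactone.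

**Step 5**
Reactants: 10 tert-butyl 6-{[(7-methoxy-2-oxo-2H-chromen-8-yl)oxy]methyl}-2-oxo-2H-pyran-5-carboxylate
Product: 11 6-{[(7-methoxy-2-oxo-2H-chromen-8-yl)oxy]methyl}-2-oxo-2H-pyran-5-carboxylic acid
Conditions: TFA–CH2Cl2 (1:2), 0 → 23 °C
Reagents that add atoms: none
Why: Acidolysis of the tert-butyl ester (loss of the tert-butyl cation as isobutene) spares both lactones, the methyl ether and the ArO–CH2 ether, whose carbon sits on an electron-poor pyranone and cannot ionise.

**Step 6**
Reactants: 11 6-{[(7-methoxy-2-oxo-2H-chromen-8-yl)oxy]methyl}-2-oxo-2H-pyran-5-carboxylic acid; 12 potassium methyl malonate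
Product: 15 methyl 3-[6-{[(7-methoxy-2-oxo-2H-chromen-8-yl)oxy]methyl}-2-oxo-2H-pyran-5-yl]-3-oxopropanoate, via acyl imidazolide 13 (not isolated), via acylmalonic half ester 14 (not isolated)
Conditions: CDI (1.2 equiv), THF, 23 °C; then 12 (2 equiv), MgCl2 (2 equiv), Et3N (3 equiv), MeCN–THF, 23 → 40 °C; 1 M HCl
Reagents that add atoms: 1,1'-carbonyldiimidazole, O=C(n1ccnc1)n1ccnc1 (imidazolyl group of 13 only; none of its atoms stay in 15)
Why: Masamune–Brooks homologation, in which acyl imidazolide 13 is C-acylated by the magnesium enolate of the malonic half ester under nearly neutral conditions and 14 loses CO2, giving the beta-keto ester without exposing the pyranone or the coumarin to a strong base or nucleophile.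

**Step 7**
Reactants: 15 methyl 3-[6-{[(7-methoxy-2-oxo-2H-chromen-8-yl)oxy]methyl}-2-oxo-2H-pyran-5-yl]-3-oxopropanoate
Product: 17 8-[(5,7-dihydroxy-2-oxo-2H-chromen-8-yl)oxy]-7-methoxy-2H-chromen-2-one (target), via chromene-2,5,7-trione 16 (not isolated)
Conditions: KN(SiMe3)2 (1.5 equiv), 18-crown-6 (1.5 equiv), THF (0.01 M), −78 → 23 °C; then 1 M HCl
Reagents that add atoms: none
Why: Proposed new method: the base first enolises the keto ester at C6 and then, in part, removes a proton from the C8 methylene, which is acidified by its aryloxy group and by conjugation through C8a=C4a with the lactone carbonyl C2 and the C5 ketone; C8 adds to the ester carbonyl C7, methoxide leaves, and trione 16 tautomerises at once to the phenoxide of 17, which makes the sequence irreversible. The closest known reaction types are the Claisen-type cyclisation of 3,5,7-trioxoalkanoates to acylphloroglucinols and the deprotonation and C-acylation of 6-alkyl-2-pyranones at the exocyclic carbon, whereas such a closure onto an intact 2-pyranone has not been described. Ring B closes in a 6-(enolendo)-exo-trig mode, and no stereocentre survives, since C8 of 16 becomes sp2 on aromatisation. Closure needs C7 syn to C4a about the C5–C6 bond, a geometry that the chelated Z enolate (O5 and the ester carbonyl oxygen on one cation) cannot reach and in which the ester is also switched off electronically; therefore potassium with 18-crown-6 replaces a chelating cation, and the base is kept below two equivalents so that mono- and dianion coexist and exchange protons, which lets the C8 carbanion that carries a non-enolised, freely rotating and fully electrophilic keto ester carry the closure. Selectivity over the two lactones rests on the non-nucleophilic base, on C7 being the only carbonyl that C8 can reach through an unstrained ring (attack at C5 would give a four-membered ring, and the lactone carbonyl of unit A is held anti to C8), and on high dilution, which holds back intermolecular addition to the pyranone. Any methoxide that opens the coumarin of unit A gives a Z-2-hydroxycinnamate, which closes again in the acidic work-up.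

**Compound list**
1 | 2,3-dihydroxy-4-methoxybenzaldehyde | COc1ccc(C=O)c(O)c1O | starting material
2 | ethyl (triphenylphosphoranylidene)acetate | CCOC(=O)C=P(c1ccccc1)(c1ccccc1)c1ccccc1 | starting material
3 | ethyl (E)-3-(2,3-dihydroxy-4-methoxyphenyl)acrylate | CCOC(=O)/C=C/c1ccc(OC)c(O)c1O | intermediate
4 | 8-hydroxy-7-methoxy-2H-chromen-2-one (8-hydroxy-7-methoxycoumarin) | COc1ccc2ccc(=O)oc2c1O | intermediate
5 | tert-butyl acetoacetate | CC(=O)CC(=O)OC(C)(C)C | starting material
6 | methyl propiolate | C#CC(=O)OC | starting material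
7 | 5-tert-butyl 1-methyl (2E)-4-acetylpent-2-enedioate (racemic, labile at C4) | COC(=O)/C=C/C(C(C)=O)C(=O)OC(C)(C)C | intermediate
8 | tert-butyl 6-methyl-2-oxo-2H-pyran-5-carboxylate | Cc1oc(=O)ccc1C(=O)OC(C)(C)C | intermediate
9 | tert-butyl 6-(bromomethyl)-2-oxo-2H-pyran-5-carboxylate | BrCc1oc(=O)ccc1C(=O)OC(C)(C)C | intermediate
10 | tert-butyl 6-{[(7-methoxy-2-oxo-2H-chromen-8-yl)oxy]methyl}-2-oxo-2H-pyran-5-carboxylate | COc1ccc2ccc(=O)oc2c1OCc1oc(=O)ccc1C(=O)OC(C)(C)C | intermediate
11 | 6-{[(7-methoxy-2-oxo-2H-chromen-8-yl)oxy]methyl}-2-oxo-2H-pyran-5-carboxylic acid | COc1ccc2ccc(=O)oc2c1OCc1oc(=O)ccc1C(=O)O | intermediate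
12 | potassium methyl malonate | COC(=O)CC(=O)[O-].[K+] | starting material
13 | 5-(1H-imidazol-1-ylcarbonyl)-6-{[(7-methoxy-2-oxo-2H-chromen-8-yl)oxy]methyl}-2H-pyran-2-one | COc1ccc2ccc(=O)oc2c1OCc1oc(=O)ccc1C(=O)n1ccnc1 | intermediate
14 | 2-(methoxycarbonyl)-3-[6-{[(7-methoxy-2-oxo-2H-chromen-8-yl)oxy]methyl}-2-oxo-2H-pyran-5-yl]-3-oxopropanoic acid (present as magnesium salt) | COC(=O)C(C(=O)O)C(=O)c1ccc(=O)oc1COc1c(OC)ccc2ccc(=O)oc12 | intermediate
15 | methyl 3-[6-{[(7-methoxy-2-oxo-2H-chromen-8-yl)oxy]methyl}-2-oxo-2H-pyran-5-yl]-3-oxopropanoate | COC(=O)CC(=O)c1ccc(=O)oc1COc1c(OC)ccc2ccc(=O)oc12 | intermediate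
16 | 8-[(7-methoxy-2-oxo-2H-chromen-8-yl)oxy]-2H-chromene-2,5,7(6H,8H)-trione (racemic, transient) | COc1ccc2ccc(=O)oc2c1OC1C(=O)CC(=O)c2ccc(=O)oc21 | intermediate
17 | 8-[(5,7-dihydroxy-2-oxo-2H-chromen-8-yl)oxy]-7-methoxy-2H-chromen-2-one | COc1ccc2ccc(=O)oc2c1Oc1c(O)cc(O)c2ccc(=O)oc12 | target

**Step count**
Total step count: 7. Longest linear sequence: 6 (steps 2 to 7, from tert-butyl acetoacetate 5).

**Steps most likely to fail**

(1) Step 7.
- What may go wrong: the substrate may rest as its keto ester enolate, with the ester carbonyl deactivated and turned away from C8. Ring closure would then be outrun by intermolecular conjugate addition of the anions to the pyranone, or by opening of the pyranone by the methoxide set free.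
- Fallback: this uses known chemistry, sets out from 4 and comes back at 17. Commercial 5,7-dihydroxycoumarin is protected (MOMCl, i-Pr2NEt, CH2Cl2) as 5,7-bis(methoxymethoxy)coumarin F1. Iodination at the doubly activated and less crowded C8 (NIS, MeCN, 23 °C) gives 8-iodo-5,7-bis(methoxymethoxy)coumarin F2. An Ullmann diaryl ether synthesis with 4 (CuI, picolinic acid, K3PO4, DMSO, 90 °C) gives 8-{[5,7-bis(methoxymethoxy)-2-oxo-2H-chromen-8-yl]oxy}-7-methoxycoumarin F3. This coupling joins two di-ortho-substituted partners and should be slow. HCl in MeOH then frees both phenols and leaves the methyl ether in place, giving 17.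

(2) Step 6.
- What may go wrong: the magnesium malonate, imidazole or an amine-generated C8 anion may attack the electrophilic pyranone ring instead of C-acylation taking place at the hindered acyl imidazolide.
- Fallback: this sets out from 11 and comes back at 15, and takes the two carbons from Meldrum's acid instead of a malonate. Acid 11 is coupled with Meldrum's acid (EDC·HCl, DMAP, CH2Cl2, 0 → 23 °C) to 5-[hydroxy(6-{[(7-methoxy-2-oxo-2H-chromen-8-yl)oxy]methyl}-2-oxo-2H-pyran-5-yl)methylidene]-2,2-dimethyl-1,3-dioxane-4,6-dione F4. Heating F4 with MeOH in toluene (80 °C) fragments it to the acylketene, which methanol traps as 15 under neutral conditions.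

(3) Step 3.
- What may go wrong: a second bromination at the methyl group, ionic bromination of the ring at C3, or loss of the tert-butyl ester through HBr.
- Fallback: this sets out from 4 and comes back at 10. It makes the ether before the pyranone and replaces steps 2 to 4.
  - Phenol 4 is alkylated with tert-butyl bromoacetate (K2CO3, DMF) to tert-butyl [(7-methoxy-2-oxo-2H-chromen-8-yl)oxy]acetate F5.
  - TFA in CH2Cl2 gives [(7-methoxy-2-oxo-2H-chromen-8-yl)oxy]acetic acid F6.
  - Coupling with Meldrum's acid (EDC·HCl, DMAP, CH2Cl2) gives 5-{1-hydroxy-2-[(7-methoxy-2-oxo-2H-chromen-8-yl)oxy]ethylidene}-2,2-dimethyl-1,3-dioxane-4,6-dione F7.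
  - Heating F7 with t-BuOH in toluene (90 °C) gives tert-butyl 4-[(7-methoxy-2-oxo-2H-chromen-8-yl)oxy]-3-oxobutanoate F8.
  - Methyl propiolate 6 under the conditions of step 2 adds to F8 to give 5-tert-butyl 1-methyl (2E)-4-{[(7-methoxy-2-oxo-2H-chromen-8-yl)oxy]acetyl}pent-2-enedioate F9, which lactonises in the same flask to 10.

**Further compounds**
F1 | step 7 | 5,7-bis(methoxymethoxy)-2H-chromen-2-one | COCOc1cc(OCOC)c2ccc(=O)oc2c1
F2 | step 7 | 8-iodo-5,7-bis(methoxymethoxy)-2H-chromen-2-one | COCOc1cc(OCOC)c2ccc(=O)oc2c1I
F3 | step 7 | 8-{[5,7-bis(methoxymethoxy)-2-oxo-2H-chromen-8-yl]oxy}-7-methoxy-2H-chromen-2-one | COCOc1cc(OCOC)c2ccc(=O)oc2c1Oc1c(OC)ccc2ccc(=O)oc12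
F4 | step 6 | 5-[hydroxy(6-{[(7-methoxy-2-oxo-2H-chromen-8-yl)oxy]methyl}-2-oxo-2H-pyran-5-yl)methylidene]-2,2-dimethyl-1,3-dioxane-4,6-dione | CC1(C)OC(=O)C(=C(O)c2ccc(=O)oc2COc2c(OC)ccc3ccc(=O)oc23)C(=O)O1
F5 | step 3 | tert-butyl [(7-methoxy-2-oxo-2H-chromen-8-yl)oxy]acetate | COc1ccc2ccc(=O)oc2c1OCC(=O)OC(C)(C)C
F6 | step 3 | [(7-methoxy-2-oxo-2H-chromen-8-yl)oxy]acetic acid | COc1ccc2ccc(=O)oc2c1OCC(=O)O
F7 | step 3 | 5-{1-hydroxy-2-[(7-methoxy-2-oxo-2H-chromen-8-yl)oxy]ethylidene}-2,2-dimethyl-1,3-dioxane-4,6-dione | CC1(C)OC(=O)C(=C(O)COc2c(OC)ccc3ccc(=O)oc23)C(=O)O1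
F8 | step 3 | tert-butyl 4-[(7-methoxy-2-oxo-2H-chromen-8-yl)oxy]-3-oxobutanoate | COc1ccc2ccc(=O)oc2c1OCC(=O)CC(=O)OC(C)(C)C
F9 | step 3 | 5-tert-butyl 1-methyl (2E)-4-{[(7-methoxy-2-oxo-2H-chromen-8-yl)oxy]acetyl}pent-2-enedioate | COC(=O)/C=C/C(C(=O)OC(C)(C)C)C(=O)COc1c(OC)ccc2ccc(=O)oc12
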